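## Retrosynthetic overview

1. Feature: in ring C the ketone carbon C4 is bonded to ring A ortho to O1, C3 is a plain CH2, and C2 carries only H, O1 and the ring B carbon. Returning the C2 hydrogen to C4 and cutting C3–C4 unfolds ring C into the salicylaldehyde O-(1-arylvinyl) ether 12.
2. Forward, an enantioselective rhodium-catalysed endo hydroacylation of 12 forms C3–C4, ring C and the C2 stereocentre in one step (13). Buffered fluoride then frees the 7-OH (14).
3. The O1–C2 bond of 12 is made at sp3 carbon by Mitsunobu etherification of salicylaldehyde 4 with bromohydrin 10, followed by loss of HBr. Cross-coupling of this di-ortho-substituted, electron-poor phenol with an ionisable 1-arylvinyl triflate is judged less dependable and is kept in reserve.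
4. Compound 4 comes from 2,4-dihydroxybenzaldehyde by C3-prenylation and 4-O-silylation. Compound 10 comes from 4-hydroxyacetophenone and isoprene (ring D), then alpha-bromination and reduction.
5. Ring order: rings A and B are bought, ring D closes in step 3, ring C closes in step 8.

Key step: step 8

Assumption: the sense of induction on this untested substrate class cannot be derived from the carbon-tethered analogues, so DTBM-SEGPHOS stands for whichever ligand antipode is found to give (2S)-13.

## Route

Step 1
Reactants: 1 2,4-dihydroxybenzaldehyde; 2 prenyl bromide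
Product: 3 2,4-dihydroxy-3-(3-methylbut-2-en-1-yl)benzaldehyde
Conditions: KOH (1.1 equiv), H2O, 0 °C → rt; dilute HCl; chromatography
Reagents that add atoms: none
Why: Phenoxide C-alkylation (nuclear prenylation) in a protic medium, where hydrogen bonding shields the oxygens and the soft allylic bromide is taken up at C3, the carbon activated by both flanking oxygens; the C5- and O-prenyl isomers that accompany it are removed by chromatography.

Step 2
Reactants: 3 2,4-dihydroxy-3-(3-methylbut-2-en-1-yl)benzaldehyde
Product: 4 2-hydroxy-3-(3-methylbut-2-en-1-yl)-4-(triisopropylsilyloxy)benzaldehyde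
Conditions: TIPSCl (1.05 equiv), imidazole, CH2Cl2, 0 °C → rt
Reagents that add atoms: triisopropylsilyl chloride, CC(C)[Si](Cl)(C(C)C)C(C)C
Why: Selective phenol silylation, since the 2-OH is locked in a hydrogen bond to the formyl oxygen and flanked on both sides, so the more acidic and more open 4-OH takes the bulky silyl group.

Step 3
Reactants: 5 4-hydroxyacetophenone; 6 isoprene
Product: 8 6-acetyl-2,2-dimethylchroman, via 4-hydroxy-3-prenylacetophenone 7 (not isolated)
Conditions: 85% H3PO4, xylene, 35 °C, slow addition of 6
Reagents that add atoms: none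
Why: Friedel–Crafts prenylation by the cation from protonated isoprene at one of the two equivalent positions ortho to OH, followed by acid-catalysed Markovnikov hydroalkoxylation of the trisubstituted alkene by the phenol, which closes ring D.

Step 4
Reactants: 8 6-acetyl-2,2-dimethylchroman
Product: 9 2-bromo-1-(2,2-dimethylchroman-6-yl)ethanone
Conditions: CuBr2 (2.1 equiv), EtOAc–CHCl3, reflux
Reagents that add atoms: CuBr2, [Cu+2].[Br-].[Br-]
Why: Alpha-bromination of an aryl methyl ketone through its enol, for which heterogeneous CuBr2 is chosen because it brominates the enol only, stops at the monobromide and leaves the acyl-deactivated alkoxyarene ring alone.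

Step 5
Reactants: 9 2-bromo-1-(2,2-dimethylchroman-6-yl)ethanone
Product: 10 (±)-2-bromo-1-(2,2-dimethylchroman-6-yl)ethanol
Conditions: NaBH4, MeOH, 0 °C; quench at pH 6–7
Reagents that add atoms: none
Why: Borohydride reduction of an alpha-bromo ketone to the bromohydrin, kept cold and quenched without base so that no epoxide forms; the carbinol centre is racemic on purpose because it becomes sp2 in step 7.

Step 6
Reactants: 4 2-hydroxy-3-(3-methylbut-2-en-1-yl)-4-(triisopropylsilyloxy)benzaldehyde; 10 (±)-2-bromo-1-(2,2-dimethylchroman-6-yl)ethanol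
Product: 11 (±)-2-[2-bromo-1-(2,2-dimethylchroman-6-yl)ethoxy]-3-prenyl-4-(triisopropylsilyloxy)benzaldehyde
Conditions: PPh3, DIAD, toluene (concentrated), 0 °C → rt
Reagents that add atoms: none
Why: Mitsunobu etherification, in which the acidic salicylaldehyde phenol protonates the betaine and its phenoxide displaces the activated para-alkoxybenzylic oxyphosphonium group at the carbon that becomes C2; the new stereocentre is racemic and is erased in step 7.

Step 7
Reactants: 11 (±)-2-[2-bromo-1-(2,2-dimethylchroman-6-yl)ethoxy]-3-prenyl-4-(triisopropylsilyloxy)benzaldehyde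
Product: 12 2-[1-(2,2-dimethylchroman-6-yl)vinyloxy]-3-prenyl-4-(triisopropylsilyloxy)benzaldehyde
Conditions: KOtBu (1.2 equiv), THF, −20 → 0 °C; pH 7 buffer; Et3N-washed silica
Reagents that add atoms: none
Why: E2 dehydrobromination of a beta-bromo ether, in which the only beta hydrogen is the benzylic oxygen-bearing C–H, bromide is a far better leaving group than the aryloxide, the aldehyde has no alpha hydrogen, and the hindered base at low temperature should spare the TIPS ether.

Step 8
Reactants: 12 2-[1-(2,2-dimethylchroman-6-yl)vinyloxy]-3-prenyl-4-(triisopropylsilyloxy)benzaldehyde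
Product: 13 (2S)-2-(2,2-dimethylchroman-6-yl)-8-prenyl-7-(triisopropylsilyloxy)chroman-4-one
Conditions: [Rh(cod)Cl]2 (2.5 mol%), DTBM-SEGPHOS (5.5 mol%; ligand antipode chosen to give (2S)-13), NaB[3,5-(CF3)2C6H3]4 (6 mol%), 2,6-di-tert-butyl-4-methylpyridine (10 mol%), 1,4-dioxane, 80 °C, argon
Reagents that add atoms: none
Why: Proposed new method: monovalent rhodium inserts into the formyl C–H bond of 12 to give an acyl rhodium hydride (trivalent rhodium), the tethered vinyl ether binds, the hydride migrates to C2 while rhodium takes the unsubstituted C3, and reductive elimination from the seven-membered acyl–alkyl rhodacycle joins C3 to C4. The closest known reaction type is the rhodium/bisphosphine-catalysed enantioselective endo hydroacylation of 1,1-disubstituted alkenes in ortho-(2-substituted allyl)benzaldehydes (to 3-substituted tetralones) and in 2-(1-arylvinyl)benzaldehydes (to 3-arylindanones); 12 is the analogue of the former with O1 in place of the benzylic CH2, and an electron-rich, oxygen-linked alkene has not been shown to insert in this sense. Ring C closes in the 6-endo mode, both alkene carbons becoming ring atoms, because the 5-exo alternative would require a tertiary C2–Rh bond and would end in a 2-aryl-2-methylbenzofuran-3-one. C2, the only new stereocentre, is fixed in the hydride migration, where the 3,5-di-tert-butyl-4-methoxyphenyl groups of the axially chiral ligand decide which face of the 1-arylvinyl ether lies on rhodium. The step needs chemoselectivity over the prenyl alkene, which is trisubstituted and sits meta to the acyl carbon out of reach of the metal, and it needs reductive elimination to outrun decarbonylation and beta-aryloxide loss from the C3–Rh alkyl, for which the weak O1 chelate, the electron-rich acyl group and the cationic, bulky bisphosphine complex are relied on. The non-hydrolysable borate counter-ion and the hindered pyridine keep acid away from the enol ether.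

Step 9
Reactants: 13 (2S)-2-(2,2-dimethylchroman-6-yl)-8-prenyl-7-(triisopropylsilyloxy)chroman-4-one
Product: 14 euchrenone a17, (2S)-2-(2,2-dimethylchroman-6-yl)-7-hydroxy-8-prenylchroman-4-one
Conditions: HF·pyridine, excess pyridine, THF, 0 °C
Reagents that add atoms: none
Why: Fluoride desilylation of an aryl silyl ether activated by the para acyl group, run in a buffered non-basic medium so that no C3 enolate forms and C2 is not scrambled by retro-oxa-Michael opening, and mild enough not to cyclise the prenyl group onto the free 7-OH.

## Compound list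

1 | 2,4-dihydroxybenzaldehyde | O=Cc1ccc(O)cc1O | starting material
2 | prenyl bromide | CC(C)=CCBr | starting material
3 | 2,4-dihydroxy-3-(3-methylbut-2-en-1-yl)benzaldehyde | CC(C)=CCc1c(O)ccc(C=O)c1O | intermediate
4 | 2-hydroxy-3-(3-methylbut-2-en-1-yl)-4-(triisopropylsilyloxy)benzaldehyde | CC(C)=CCc1c(O[Si](C(C)C)(C(C)C)C(C)C)ccc(C=O)c1O | intermediate
5 | 4-hydroxyacetophenone | CC(=O)c1ccc(O)cc1 | starting material
6 | isoprene | C=CC(C)=C | starting material
7 | 4-hydroxy-3-prenylacetophenone (not isolated) | CC(=O)c1ccc(O)c(CC=C(C)C)c1 | intermediate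
8 | 6-acetyl-2,2-dimethylchroman | CC(=O)c1ccc2c(c1)CCC(C)(C)O2 | intermediate
9 | 2-bromo-1-(2,2-dimethylchroman-6-yl)ethanone | O=C(CBr)c1ccc2c(c1)CCC(C)(C)O2 | intermediate
10 | (±)-2-bromo-1-(2,2-dimethylchroman-6-yl)ethanol | OC(CBr)c1ccc2c(c1)CCC(C)(C)O2 | intermediate
11 | (±)-2-[2-bromo-1-(2,2-dimethylchroman-6-yl)ethoxy]-3-prenyl-4-(triisopropylsilyloxy)benzaldehyde | CC(C)=CCc1c(O[Si](C(C)C)(C(C)C)C(C)C)ccc(C=O)c1OC(CBr)c1ccc2c(c1)CCC(C)(C)O2 | intermediate
12 | 2-[1-(2,2-dimethylchroman-6-yl)vinyloxy]-3-prenyl-4-(triisopropylsilyloxy)benzaldehyde | CC(C)=CCc1c(O[Si](C(C)C)(C(C)C)C(C)C)ccc(C=O)c1OC(=C)c1ccc2c(c1)CCC(C)(C)O2 | intermediate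
13 | (2S)-2-(2,2-dimethylchroman-6-yl)-8-prenyl-7-(triisopropylsilyloxy)chroman-4-one | CC(C)=CCc1c(O[Si](C(C)C)(C(C)C)C(C)C)ccc2c1O[C@H](c1ccc3c(c1)CCC(C)(C)O3)CC2=O | intermediate
14 | euchrenone a17 | CC(C)=CCc1c(O)ccc2c1O[C@H](c1ccc3c(c1)CCC(C)(C)O3)CC2=O | target

## Step count

Total steps: 9.
Longest linear sequence: 7 (steps 3, 4, 5, 6, 7, 8, 9).

## Steps most likely to fail

**1. Step 8.**
- The hydride may be delivered to C3 instead of C2, which gives exo closure.
- The acyl rhodium hydride may decarbonylate.
- The C2–O1 bond may break by beta-aryloxide elimination from the C3–Rh alkyl.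
- The enol ether may attack the aldehyde under Lewis or Brønsted acid activation.
- The two alkene faces may be poorly distinguished.

The fallback uses known chemistry. It sets out from 4 and 6 and returns at 13. MeMgBr (2.2 equiv, THF, 0 °C) should add to 4 to give 1-[2-hydroxy-3-prenyl-4-(triisopropylsilyloxy)phenyl]ethanol F1. MnO2 in CH2Cl2 should oxidise this to 2-hydroxy-3-prenyl-4-(triisopropylsilyloxy)acetophenone F2. Heating with N,N-dimethylformamide dimethyl acetal in toluene should give (E)-3-(dimethylamino)-1-[2-hydroxy-3-prenyl-4-(triisopropylsilyloxy)phenyl]prop-2-en-1-one F3. Brief mild acid treatment should close it to 8-prenyl-7-(triisopropylsilyloxy)chromen-4-one F4. In parallel, 4-bromophenol and 6 (85% H3PO4) should give 6-bromo-2,2-dimethylchroman F5. Treatment with n-BuLi, B(OiPr)3 and aqueous acid then gives (2,2-dimethylchroman-6-yl)boronic acid F6. Asymmetric conjugate addition of F6 to F4 is a known route to enantioenriched flavanones from chromones. It would be run with Pd(OCOCF3)2, the suitable antipode of the tert-butyl pyridine-oxazoline ligand, NH4PF6 and H2O in ClCH2CH2Cl at 60 °C. It sets C2 by forming the C2–aryl bond and gives 13.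

**2. Step 6.**
- The di-ortho-substituted phenoxide may attack too slowly. The reduced azodicarboxylate would then capture the benzylic carbon, or the oxyphosphonium ion would ionise and eliminate.
- The base-sensitive step 7 depends on the same intermediate.

The fallback sets out from 8 and 4 and returns at 12, bypassing steps 4 to 7. Kinetic enolisation of 8 (KN(SiMe3)2, THF, −78 °C) and O-sulfonylation with N-phenylbis(trifluoromethanesulfonimide) should give 1-(2,2-dimethylchroman-6-yl)vinyl trifluoromethanesulfonate F7. C(sp2)–O cross-coupling of F7 with 4 forms the O1–C2 bond directly at the alkene carbon and gives 12. The conditions would be Pd2(dba)3, 2-(di-tert-butylphosphino)biphenyl and K3PO4 in toluene at 80 °C.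

**3. Step 1.**
- Alkylation may spread over C3, C5 and oxygen.
- Alkylation may run on to bis-prenylation, which makes the separation wasteful.

The fallback sets out from 1 and returns at 3. Selective alkylation of the free 4-OH with 3-chloro-3-methylbut-1-yne (DBU, catalytic CuCl2, MeCN, 0 °C) should give 2-hydroxy-4-(2-methylbut-3-yn-2-yloxy)benzaldehyde F8. Semihydrogenation (H2, Pd/CaCO3 poisoned with Pb(OAc)2, quinoline, EtOAc) should give 2-hydroxy-4-(2-methylbut-3-en-2-yloxy)benzaldehyde F9. Heating F9 in N,N-diethylaniline should trigger an aromatic Claisen rearrangement. It delivers the inverted allyl unit as a prenyl group to C3, the ortho position favoured by the bond fixation of the chelated salicylaldehyde, and gives 3.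

## Further compounds

F1 | step 8 | 1-[2-hydroxy-3-prenyl-4-(triisopropylsilyloxy)phenyl]ethanol (racemic) | CC(O)c1ccc(O[Si](C(C)C)(C(C)C)C(C)C)c(CC=C(C)C)c1O
F2 | step 8 | 2-hydroxy-3-prenyl-4-(triisopropylsilyloxy)acetophenone | CC(=O)c1ccc(O[Si](C(C)C)(C(C)C)C(C)C)c(CC=C(C)C)c1O
F3 | step 8 | (E)-3-(dimethylamino)-1-[2-hydroxy-3-prenyl-4-(triisopropylsilyloxy)phenyl]prop-2-en-1-one | CN(C)/C=C/C(=O)c1ccc(O[Si](C(C)C)(C(C)C)C(C)C)c(CC=C(C)C)c1O
F4 | step 8 | 8-prenyl-7-(triisopropylsilyloxy)chromen-4-one | CC(C)=CCc1c(O[Si](C(C)C)(C(C)C)C(C)C)ccc2c1OC=CC2=O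
F5 | step 8 | 6-bromo-2,2-dimethylchroman | CC1(C)CCc2cc(Br)ccc2O1
F6 | step 8 | (2,2-dimethylchroman-6-yl)boronic acid | CC1(C)CCc2cc(B(O)O)ccc2O1
F7 | step 6 | 1-(2,2-dimethylchroman-6-yl)vinyl trifluoromethanesulfonate | C=C(OS(=O)(=O)C(F)(F)F)c1ccc2c(c1)CCC(C)(C)O2
F8 | step 1 | 2-hydroxy-4-(2-methylbut-3-yn-2-yloxy)benzaldehyde | C#CC(C)(C)Oc1ccc(C=O)c(O)c1
F9 | step 1 | 2-hydroxy-4-(2-methylbut-3-en-2-yloxy)benzaldehyde | C=CC(C)(C)Oc1ccc(C=O)c(O)c1
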